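The route rests on cutting the tetrasubstituted C5=C6 double bond of the carbocycle (1-benzofuranone numbering; C5 carries the pentanyl chain, C6 the CH2O arm, flanked by C4 and C7). The trans-fused α-methylene-γ-butyrolactone is built first. Olefin ring-closing metathesis then joins two 1,1-disubstituted alkenes that hang from C3a (via C4) and C7a (via C7), which closes the six-membered ring and creates the fully substituted alkene in one operation. The precursor is a monocyclic trans-4,5-disubstituted 3-methylideneoxolan-2-one, assembled by chromium-mediated γ-allylation of a citronellal-derived α-methylene aldehyde with a 3-(bromomethyl)butenolide. The C4 acetate is set afterwards by Mitsunobu inversion.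

Key step: step 11

Remark: the target is read as (3aS,4S,7aR) with a (2S) side chain, i.e. a trans-fused lactone with the 4-acetoxy group cis to the C3a–C3 bond; bicyclic compounds are numbered as 1-benzofuran-2(3H)-ones (O1, C2=O, C3=CH2, C3a, C4, C5, C6, C7, C7a).

**Step 1**
Reactants: 1 (S)-citronellal
Product: 2 (6S)-8,8-dimethoxy-2,6-dimethyloct-2-ene
Conditions: HC(OMe)3, PPTS (cat.), MeOH, rt
Reagents that add atoms: trimethyl orthoformate COC(OC)OC; methanol CO
Why: Acid-catalysed acetalisation, with the orthoformate as water scavenger, masks the aldehyde before the alkene is cleaved; the remote stereocentre is not involved.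

**Step 2**
Reactants: 2 (6S)-8,8-dimethoxy-2,6-dimethyloct-2-ene
Product: 5 (4S)-6,6-dimethoxy-4-methylhexan-1-ol, via ozonide 3 (not isolated), via aldehyde 4 (not isolated)
Conditions: O3, CH2Cl2, −78 °C; then NaBH4, MeOH, −78 °C → rt
Reagents that add atoms: ozone [O-][O+]=O
Why: Ozonolysis of the only alkene and borohydride reduction of the ozonide should give the primary alcohol, shortened by the isopropylidene unit, with acetal and stereocentre untouched.

**Step 3**
Reactants: 5 (4S)-6,6-dimethoxy-4-methylhexan-1-ol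
Product: 6 tert-butyl{[(4S)-6,6-dimethoxy-4-methylhexyl]oxy}diphenylsilane
Conditions: TBDPSCl, imidazole, CH2Cl2, rt
Reagents that add atoms: tert-butyl(chloro)diphenylsilane CC(C)(C)[Si](Cl)(c1ccccc1)c1ccccc1
Why: Imidazole-promoted silylation of the primary alcohol; TBDPS is chosen because it must survive the acidic acetal cleavage and all later steps.

**Step 4**
Reactants: 6 tert-butyl{[(4S)-6,6-dimethoxy-4-methylhexyl]oxy}diphenylsilane
Product: 7 (3S)-6-[(tert-butyldiphenylsilyl)oxy]-3-methylhexanal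
Conditions: AcOH/THF/H2O (3:1:1), 45 °C
Reagents that add atoms: water O
Why: Aqueous acid hydrolysis of the dimethyl acetal (acetal deprotection), to which the TBDPS ether is stable.

**Step 5**
Reactants: 7 (3S)-6-[(tert-butyldiphenylsilyl)oxy]-3-methylhexanal
Product: 8 (3S)-6-[(tert-butyldiphenylsilyl)oxy]-3-methyl-2-methylidenehexanal
Conditions: aq. HCHO (37 %), pyrrolidine (10 mol %), propionic acid (10 mol %), i-PrOH, 45 °C
Reagents that add atoms: formaldehyde C=O
Why: Amine/acid-catalysed α-methylenation (Mannich condensation–elimination) turns the α-CH2 into the 1,1-disubstituted enal; the β-stereocentre is not enolisable in the saturated aldehyde and the mild conditions should not isomerise the product.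

**Step 6**
Reactants: 9 3-chloro-2-(chloromethyl)prop-1-ene (3 equiv), 10 (4-methoxyphenyl)methanol
Product: 11 1-({[2-(chloromethyl)prop-2-en-1-yl]oxy}methyl)-4-methoxybenzene
Conditions: NaH, THF, 0 °C; then 9, Bu4NI (cat.), rt
Reagents that add atoms: none
Why: Williamson ether synthesis; the excess of the bis-allylic dichloride favours mono-substitution.

**Step 7**
Reactants: 11 1-({[2-(chloromethyl)prop-2-en-1-yl]oxy}methyl)-4-methoxybenzene, 12 acrolein
Product: 16 (3R)-5-{[(4-methoxyphenyl)methoxy]methyl}hexa-1,5-dien-3-ol, via allyl Grignard reagent 13 (not isolated), via allylborane 14 (not isolated), via borinate adduct 15 (not isolated)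
Conditions: Mg, THF, 0 °C; (+)-Ipc2BOMe (from (−)-α-pinene), Et2O, −78 °C → rt; 12, −78 °C; then NaOH, H2O2, rt
Reagents that add atoms: none
Why: Brown asymmetric allylboration: the (+)-Ipc2B-allyl reagent should deliver the 2-substituted allyl group to the Re face of acrolein through a chair transition state, setting the (R)-carbinol that becomes C7a.

**Step 8**
Reactants: 16 (3R)-5-{[(4-methoxyphenyl)methoxy]methyl}hexa-1,5-dien-3-ol, 17 2-(bromomethyl)prop-2-enoic acid
Product: 19 (3R)-5-{[(4-methoxyphenyl)methoxy]methyl}hexa-1,5-dien-3-yl 2-(bromomethyl)prop-2-enoate, via acid chloride 18 (not isolated)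
Conditions: 17, (COCl)2, DMF (cat.), CH2Cl2, 0 °C → rt; then 16, 2,6-lutidine, CH2Cl2, −20 → 0 °C
Reagents that add atoms: none
Why: Acylation of the secondary alcohol by the acid chloride made in the flask, with retention at the carbinol; the hindered base avoids SN2' attack on the bromomethyl acrylate.

**Step 9**
Reactants: 19 (3R)-5-{[(4-methoxyphenyl)methoxy]methyl}hexa-1,5-dien-3-yl 2-(bromomethyl)prop-2-enoate
Product: 20 (5R)-3-(bromomethyl)-5-(2-{[(4-methoxyphenyl)methoxy]methyl}prop-2-en-1-yl)furan-2(5H)-one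
Conditions: Grubbs II (5 mol %), CH2Cl2 (5 mM), 40 °C
Reagents that add atoms: none
Why: Ring-closing metathesis of the vinyl group with the acrylate alkene closes the lactone ring as a butenolide with loss of ethene; the third alkene could only give a cyclobutene or a tetrasubstituted six-membered lactone and should stay out.

**Step 10**
Reactants: 20 (5R)-3-(bromomethyl)-5-(2-{[(4-methoxyphenyl)methoxy]methyl}prop-2-en-1-yl)furan-2(5H)-one, 8 (3S)-6-[(tert-butyldiphenylsilyl)oxy]-3-methyl-2-methylidenehexanal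
Product: 22 (4R,5R)-4-[(1R,3S)-6-[(tert-butyldiphenylsilyl)oxy]-1-hydroxy-3-methyl-2-methylidenehexyl]-5-(2-{[(4-methoxyphenyl)methoxy]methyl}prop-2-en-1-yl)-3-methylideneoxolan-2-one, via allylchromium species 21 (not isolated)
Conditions: CrCl2 (4 equiv), THF, 0 °C → rt; aqueous work-up
Reagents that add atoms: none
Why: Nozaki–Hiyama-type Barbier γ-allylation: the allylchromium(III) species should add to the aldehyde through a chair Zimmerman–Traxler transition state on the butenolide face anti to the C5 arm, which unveils the α-methylene lactone, sets the trans 4,5-relationship (future C3a/C7a) and gives the (1R)-carbinol, epimeric to the target at the future C4.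

**Step 11**
Reactants: 22 (4R,5R)-4-[(1R,3S)-6-[(tert-butyldiphenylsilyl)oxy]-1-hydroxy-3-methyl-2-methylidenehexyl]-5-(2-{[(4-methoxyphenyl)methoxy]methyl}prop-2-en-1-yl)-3-methylideneoxolan-2-one
Product: 23 (3aR,4R,7aR)-5-[(2S)-5-[(tert-butyldiphenylsilyl)oxy]pentan-2-yl]-4-hydroxy-6-{[(4-methoxyphenyl)methoxy]methyl}-3-methylidene-3a,4,7,7a-tetrahydro-1-benzofuran-2(3H)-one
Conditions: Stewart–Grubbs catalyst (10 mol %, two portions), 1,4-benzoquinone (20 mol %), toluene (2 mM), 80 °C, Ar sparge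
Reagents that add atoms: none
Why: Olefin ring-closing metathesis: the ruthenium methylidene should load on the unhindered 2-(PMBO-methyl)allyl alkene, and the resulting alkylidene at the future C6 engages the 1,1-disubstituted alkene at the future C5 through a ruthenacyclobutane ([2+2]/retro-[2+2]) with loss of ethene. The closest known reaction type is RCM to tetrasubstituted cycloalkenes with sterically slimmed (o-tolyl NHC) ruthenium catalysts. The carbocycle closes as a six-membered ring onto the existing lactone, the two arms sitting trans on adjacent oxolanone carbons (C4, C5) so that the trans-fused bicycle results. No stereocentre is formed; C3a, C4, C7a and the side-chain centre are carried through untouched. The step needs chemoselectivity among four 1,1-disubstituted alkenes, which the substrate secures because the electron-poor α-methylene lactone alkene could only close to a cyclobutene or an anti-Bredt bridged alkene, while high dilution disfavours dimerisation. The free allylic hydroxyl should assist the hindered closure, and benzoquinone suppresses Ru–H isomerisation of the allylic alcohol.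

**Step 12**
Reactants: 23 (3aR,4R,7aR)-5-[(2S)-5-[(tert-butyldiphenylsilyl)oxy]pentan-2-yl]-4-hydroxy-6-{[(4-methoxyphenyl)methoxy]methyl}-3-methylidene-3a,4,7,7a-tetrahydro-1-benzofuran-2(3H)-one
Product: 24 (3aS,4S,7aR)-5-[(2S)-5-[(tert-butyldiphenylsilyl)oxy]pentan-2-yl]-6-{[(4-methoxyphenyl)methoxy]methyl}-3-methylidene-2-oxo-2,3,3a,4,7,7a-hexahydro-1-benzofuran-4-yl acetate
Conditions: PPh3, DIAD (betaine pre-formed), AcOH, toluene, 0 °C → rt
Reagents that add atoms: acetic acid CC(=O)O
Why: Mitsunobu esterification with SN2 inversion installs the acetate and corrects C4 to the pseudoaxial (4S) configuration; the pseudo-equatorial oxyphosphonium has no antiperiplanar hydrogen for E2, and SN2' would have to attack the fully substituted C6.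

**Step 13**
Reactants: 24 (3aS,4S,7aR)-5-[(2S)-5-[(tert-butyldiphenylsilyl)oxy]pentan-2-yl]-6-{[(4-methoxyphenyl)methoxy]methyl}-3-methylidene-2-oxo-2,3,3a,4,7,7a-hexahydro-1-benzofuran-4-yl acetate
Product: 25 (3aS,4S,7aR)-5-[(2S)-5-[(tert-butyldiphenylsilyl)oxy]pentan-2-yl]-6-(hydroxymethyl)-3-methylidene-2-oxo-2,3,3a,4,7,7a-hexahydro-1-benzofuran-4-yl acetate
Conditions: DDQ (1.3 equiv), CH2Cl2/pH 7 buffer (10:1), 0 °C
Reagents that add atoms: none
Why: Oxidative PMB ether cleavage by DDQ (benzylic oxidation, then hydrolysis) should free the primary allylic alcohol while acetate, silyl ether and alkenes are retained.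

**Step 14**
Reactants: 25 (3aS,4S,7aR)-5-[(2S)-5-[(tert-butyldiphenylsilyl)oxy]pentan-2-yl]-6-(hydroxymethyl)-3-methylidene-2-oxo-2,3,3a,4,7,7a-hexahydro-1-benzofuran-4-yl acetate
Product: 26 [(3aS,4S,7aR)-4-(acetyloxy)-5-[(2S)-5-[(tert-butyldiphenylsilyl)oxy]pentan-2-yl]-3-methylidene-2-oxo-2,3,3a,4,7,7a-hexahydro-1-benzofuran-6-yl]methyl 2-methylprop-2-enoate
Conditions: methacrylic anhydride, Et3N, DMAP (cat.), CH2Cl2, 0 °C
Reagents that add atoms: methacrylic anhydride C=C(C)C(=O)OC(=O)C(C)=C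
Why: DMAP-catalysed acylation of the unhindered primary allylic alcohol installs the methacrylate.

**Step 15**
Reactants: 26 [(3aS,4S,7aR)-4-(acetyloxy)-5-[(2S)-5-[(tert-butyldiphenylsilyl)oxy]pentan-2-yl]-3-methylidene-2-oxo-2,3,3a,4,7,7a-hexahydro-1-benzofuran-6-yl]methyl 2-methylprop-2-enoate
Product: 27 [(3aS,4S,7aR)-4-(acetyloxy)-5-[(2S)-5-hydroxypentan-2-yl]-3-methylidene-2-oxo-2,3,3a,4,7,7a-hexahydro-1-benzofuran-6-yl]methyl 2-methylprop-2-enoate (CNP0114085.1)
Conditions: HF·pyridine, THF/pyridine, 0 °C → rt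
Reagents that add atoms: none
Why: Fluoride-mediated desilylation under buffered, non-basic conditions should release the primary alcohol without touching the two esters or the α-methylene lactone.

**Compound list**

1 | (3S)-3,7-dimethyloct-6-enal, (S)-citronellal | C[C@@H](CCC=C(C)C)CC=O | starting material
2 | (6S)-8,8-dimethoxy-2,6-dimethyloct-2-ene | C[C@@H](CCC=C(C)C)CC(OC)OC | intermediate
3 | 3-[(3S)-5,5-dimethoxy-3-methylpentyl]-5,5-dimethyl-1,2,4-trioxolane (ozonide, not isolated) | C[C@@H](CCC1OOC(C)(C)O1)CC(OC)OC | intermediate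
4 | (4S)-6,6-dimethoxy-4-methylhexanal (not isolated) | C[C@@H](CCC=O)CC(OC)OC | intermediate
5 | (4S)-6,6-dimethoxy-4-methylhexan-1-ol | C[C@@H](CCCO)CC(OC)OC | intermediate
6 | tert-butyl{[(4S)-6,6-dimethoxy-4-methylhexyl]oxy}diphenylsilane | C[C@@H](CCCO[Si](c1ccccc1)(c1ccccc1)C(C)(C)C)CC(OC)OC | intermediate
7 | (3S)-6-[(tert-butyldiphenylsilyl)oxy]-3-methylhexanal | C[C@@H](CCCO[Si](c1ccccc1)(c1ccccc1)C(C)(C)C)CC=O | intermediate
8 | (3S)-6-[(tert-butyldiphenylsilyl)oxy]-3-methyl-2-methylidenehexanal | C[C@@H](CCCO[Si](c1ccccc1)(c1ccccc1)C(C)(C)C)C(=C)C=O | intermediate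
9 | 3-chloro-2-(chloromethyl)prop-1-ene | C=C(CCl)CCl | starting material
10 | (4-methoxyphenyl)methanol | COc1ccc(CO)cc1 | starting material
11 | 1-({[2-(chloromethyl)prop-2-en-1-yl]oxy}methyl)-4-methoxybenzene | C=C(CCl)COCc1ccc(OC)cc1 | intermediate
12 | prop-2-enal, acrolein | C=CC=O | starting material
13 | [2-({[(4-methoxyphenyl)methoxy]}methyl)prop-2-en-1-yl]magnesium chloride (not isolated) | C=C(C[Mg]Cl)COCc1ccc(OC)cc1 | intermediate
14 | [2-({[(4-methoxyphenyl)methoxy]}methyl)prop-2-en-1-yl]bis(isopinocampheyl)borane, Ipc groups from (−)-α-pinene (not isolated) | C=C(COCc1ccc(OC)cc1)CB([C@H]1C[C@H]2C[C@@H]([C@@H]1C)C2(C)C)[C@H]1C[C@H]2C[C@@H]([C@@H]1C)C2(C)C | intermediate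
15 | (3R)-5-{[(4-methoxyphenyl)methoxy]methyl}hexa-1,5-dien-3-yl bis(isopinocampheyl)borinate (not isolated) | C=C(COCc1ccc(OC)cc1)C[C@@H](OB([C@H]1C[C@H]2C[C@@H]([C@@H]1C)C2(C)C)[C@H]1C[C@H]2C[C@@H]([C@@H]1C)C2(C)C)C=C | intermediate
16 | (3R)-5-{[(4-methoxyphenyl)methoxy]methyl}hexa-1,5-dien-3-ol | C=C(COCc1ccc(OC)cc1)C[C@@H](O)C=C | intermediate
17 | 2-(bromomethyl)prop-2-enoic acid | C=C(CBr)C(=O)O | starting material
18 | 2-(bromomethyl)prop-2-enoyl chloride (not isolated) | C=C(CBr)C(=O)Cl | intermediate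
19 | (3R)-5-{[(4-methoxyphenyl)methoxy]methyl}hexa-1,5-dien-3-yl 2-(bromomethyl)prop-2-enoate | C=C(COCc1ccc(OC)cc1)C[C@@H](OC(=O)C(=C)CBr)C=C | intermediate
20 | (5R)-3-(bromomethyl)-5-(2-{[(4-methoxyphenyl)methoxy]methyl}prop-2-en-1-yl)furan-2(5H)-one | C=C(COCc1ccc(OC)cc1)C[C@H]1OC(=O)C(CBr)=C1 | intermediate
21 | {[(5R)-5-(2-{[(4-methoxyphenyl)methoxy]methyl}prop-2-en-1-yl)-2-oxo-2,5-dihydrofuran-3-yl]methyl}chromium(III) dichloride (not isolated) | C=C(COCc1ccc(OC)cc1)C[C@H]1OC(=O)C(C[Cr](Cl)Cl)=C1 | intermediate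
22 | (4R,5R)-4-[(1R,3S)-6-[(tert-butyldiphenylsilyl)oxy]-1-hydroxy-3-methyl-2-methylidenehexyl]-5-(2-{[(4-methoxyphenyl)methoxy]methyl}prop-2-en-1-yl)-3-methylideneoxolan-2-one | C=C(COCc1ccc(OC)cc1)C[C@H]1OC(=O)C(=C)[C@@H]1[C@@H](O)C(=C)[C@@H](C)CCCO[Si](c1ccccc1)(c1ccccc1)C(C)(C)C | intermediate
23 | (3aR,4R,7aR)-5-[(2S)-5-[(tert-butyldiphenylsilyl)oxy]pentan-2-yl]-4-hydroxy-6-{[(4-methoxyphenyl)methoxy]methyl}-3-methylidene-3a,4,7,7a-tetrahydro-1-benzofuran-2(3H)-one | COc1ccc(COCC2=C([C@@H](C)CCCO[Si](c3ccccc3)(c3ccccc3)C(C)(C)C)[C@H](O)[C@H]3C(=C)C(=O)O[C@@H]3C2)cc1 | intermediate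
24 | (3aS,4S,7aR)-5-[(2S)-5-[(tert-butyldiphenylsilyl)oxy]pentan-2-yl]-6-{[(4-methoxyphenyl)methoxy]methyl}-3-methylidene-2-oxo-2,3,3a,4,7,7a-hexahydro-1-benzofuran-4-yl acetate | COc1ccc(COCC2=C([C@@H](C)CCCO[Si](c3ccccc3)(c3ccccc3)C(C)(C)C)[C@@H](OC(C)=O)[C@H]3C(=C)C(=O)O[C@@H]3C2)cc1 | intermediate
25 | (3aS,4S,7aR)-5-[(2S)-5-[(tert-butyldiphenylsilyl)oxy]pentan-2-yl]-6-(hydroxymethyl)-3-methylidene-2-oxo-2,3,3a,4,7,7a-hexahydro-1-benzofuran-4-yl acetate | OCC1=C([C@@H](C)CCCO[Si](c2ccccc2)(c2ccccc2)C(C)(C)C)[C@@H](OC(C)=O)[C@H]2C(=C)C(=O)O[C@@H]2C1 | intermediate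
26 | [(3aS,4S,7aR)-4-(acetyloxy)-5-[(2S)-5-[(tert-butyldiphenylsilyl)oxy]pentan-2-yl]-3-methylidene-2-oxo-2,3,3a,4,7,7a-hexahydro-1-benzofuran-6-yl]methyl 2-methylprop-2-enoate | C=C(C)C(=O)OCC1=C([C@@H](C)CCCO[Si](c2ccccc2)(c2ccccc2)C(C)(C)C)[C@@H](OC(C)=O)[C@H]2C(=C)C(=O)O[C@@H]2C1 | intermediate
27 | [(3aS,4S,7aR)-4-(acetyloxy)-5-[(2S)-5-hydroxypentan-2-yl]-3-methylidene-2-oxo-2,3,3a,4,7,7a-hexahydro-1-benzofuran-6-yl]methyl 2-methylprop-2-enoate | C=C(C)C(=O)OCC1=C([C@@H](C)CCCO)[C@@H](OC(C)=O)[C@H]2C(=C)C(=O)O[C@@H]2C1 | target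

**Step count and risks**

Total step count: 15. Longest linear sequence: 11 steps (steps 1–5, then 10–15).

Steps most likely to fail:

1. Step 11 (ring-closing metathesis). The alkylidene formed on the C6 arm may not engage the congested alkene at C5, so that dimerisation, isomerisation of the allylic alcohol or catalyst decomposition outruns ring closure. Fallback (relay ring-closing metathesis): setting out from aldehyde 7, an amine-catalysed cross-aldol condensation with 2-(allyloxy)benzaldehyde (pyrrolidine, PhCO2H cat., toluene, 60 °C) should give (2E)-2-[(2S)-5-[(tert-butyldiphenylsilyl)oxy]pentan-2-yl]-3-[2-(prop-2-en-1-yloxy)phenyl]prop-2-enal F1. Chromium(II)-mediated coupling of F1 with bromide 20, as in step 10, should give the relay-armed adduct (4R,5R)-4-{(1R,2E)-2-[(2S)-5-[(tert-butyldiphenylsilyl)oxy]pentan-2-yl]-1-hydroxy-3-[2-(prop-2-en-1-yloxy)phenyl]prop-2-en-1-yl}-5-(2-{[(4-methoxyphenyl)methoxy]methyl}prop-2-en-1-yl)-3-methylideneoxolan-2-one F2. With Grubbs II (toluene, 60–80 °C) the catalyst loads on the O-allyl group and expels 2H-chromene, which places the alkylidene directly on the hindered carbon; this then only has to close onto the unhindered allyl alkene. The fallback comes back to the route at 23.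

2. Step 12 (Mitsunobu inversion). Ionisation or elimination of the activated allylic alcohol, or acylation with retention, may compete with clean SN2 displacement at the hindered carbinol. Fallback (set the acetoxy centre during C–C bond formation through an open transition state): setting out from bromide 20, Pd(0)-catalysed stannylation with hexabutylditin should give (5R)-5-(2-{[(4-methoxyphenyl)methoxy]methyl}prop-2-en-1-yl)-3-[(tributylstannyl)methyl]furan-2(5H)-one F3. BF3·OEt2-promoted addition of F3 to enal 8 at −78 °C proceeds through an open antiperiplanar transition state and should give the syn adduct (4R,5R)-4-[(1S,3S)-6-[(tert-butyldiphenylsilyl)oxy]-1-hydroxy-3-methyl-2-methylidenehexyl]-5-(2-{[(4-methoxyphenyl)methoxy]methyl}prop-2-en-1-yl)-3-methylideneoxolan-2-one F4, again anti to the C5 arm. Acetylation (Ac2O, pyridine, DMAP) should give (1S,3S)-6-[(tert-butyldiphenylsilyl)oxy]-1-[(2R,3S)-2-(2-{[(4-methoxyphenyl)methoxy]methyl}prop-2-en-1-yl)-4-methylidene-5-oxooxolan-3-yl]-3-methyl-2-methylidenehexyl acetate F5. Ring-closing metathesis of F5 under the conditions of step 11 comes back to the route at 24.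

3. Step 7 (asymmetric allylboration). Wurtz coupling during formation of the functionalised allyl Grignard reagent and imperfect facial control with the small aldehyde may lower conversion and enantiomeric purity. Fallback (resolution instead of reagent control): setting out from chloride 11 and acrolein 12, an indium-mediated Barbier allylation (In, THF/H2O, rt) should give racemic 5-{[(4-methoxyphenyl)methoxy]methyl}hexa-1,5-dien-3-ol F6. Lipase-catalysed kinetic resolution (Candida antarctica lipase B, vinyl acetate, hexane, rt) should acetylate the (S)-enantiomer and leave the (R)-alcohol, which is compound 16, where the route is rejoined.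

**Further compounds**

F1 | step 11 | (2E)-2-[(2S)-5-[(tert-butyldiphenylsilyl)oxy]pentan-2-yl]-3-[2-(prop-2-en-1-yloxy)phenyl]prop-2-enal | O=C/C(=C/c1ccccc1OCC=C)[C@@H](C)CCCO[Si](c1ccccc1)(c1ccccc1)C(C)(C)C
F2 | step 11 | (4R,5R)-4-{(1R,2E)-2-[(2S)-5-[(tert-butyldiphenylsilyl)oxy]pentan-2-yl]-1-hydroxy-3-[2-(prop-2-en-1-yloxy)phenyl]prop-2-en-1-yl}-5-(2-{[(4-methoxyphenyl)methoxy]methyl}prop-2-en-1-yl)-3-methylideneoxolan-2-one | C=C(COCc1ccc(OC)cc1)C[C@H]1OC(=O)C(=C)[C@@H]1[C@@H](O)/C(=C/c1ccccc1OCC=C)[C@@H](C)CCCO[Si](c1ccccc1)(c1ccccc1)C(C)(C)C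
F3 | step 12 | (5R)-5-(2-{[(4-methoxyphenyl)methoxy]methyl}prop-2-en-1-yl)-3-[(tributylstannyl)methyl]furan-2(5H)-one | C=C(COCc1ccc(OC)cc1)C[C@H]1OC(=O)C(C[Sn](CCCC)(CCCC)CCCC)=C1
F4 | step 12 | (4R,5R)-4-[(1S,3S)-6-[(tert-butyldiphenylsilyl)oxy]-1-hydroxy-3-methyl-2-methylidenehexyl]-5-(2-{[(4-methoxyphenyl)methoxy]methyl}prop-2-en-1-yl)-3-methylideneoxolan-2-one | C=C(COCc1ccc(OC)cc1)C[C@H]1OC(=O)C(=C)[C@@H]1[C@H](O)C(=C)[C@@H](C)CCCO[Si](c1ccccc1)(c1ccccc1)C(C)(C)C
F5 | step 12 | (1S,3S)-6-[(tert-butyldiphenylsilyl)oxy]-1-[(2R,3S)-2-(2-{[(4-methoxyphenyl)methoxy]methyl}prop-2-en-1-yl)-4-methylidene-5-oxooxolan-3-yl]-3-methyl-2-methylidenehexyl acetate | C=C(COCc1ccc(OC)cc1)C[C@H]1OC(=O)C(=C)[C@@H]1[C@H](OC(C)=O)C(=C)[C@@H](C)CCCO[Si](c1ccccc1)(c1ccccc1)C(C)(C)C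
F6 | step 7 | racemic 5-{[(4-methoxyphenyl)methoxy]methyl}hexa-1,5-dien-3-ol | C=C(COCc1ccc(OC)cc1)CC(O)C=C
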